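**Retrosynthetic overview**
- Target ⇐ global O-debenzylation ⇐ phenol-selective 7-O-acylation of 5,3',4'-tri-O-benzylcatechin with tri-O-benzylgalloyl chloride.
- Ring C (the only ring made, closed last) ⇐ C2–O1 ketalisation plus C2–H ionic hydrogenation of an (S)-α-hydroxy aryl ketone; the C3 centre dictates 2,3-trans.
- Key C2–C3 bond ⇐ enantioselective cross-benzoin: the acyl anion (Breslow intermediate) of the ring B aldehyde adds to the ring A arylacetaldehyde.
- Ring A arylacetaldehyde ⇐ 2,4,6-trihydroxybenzaldehyde by MOM/benzyl differentiation (MOM on the future O1 and O7, benzyl on O5) and one-carbon homologation.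
- Rings A and B are bought as arenes.

The triazolium salt of step 4 is used as the enantiomer that gives the (S)-ketol; one calibration run settles the choice.

**Step 1**
Reactants: 1 2,4,6-trihydroxybenzaldehyde
Product: 2 2-hydroxy-4,6-bis(methoxymethoxy)benzaldehyde
Conditions: MOMCl (2.2 equiv), K2CO3, acetone, 0 °C → rt
Reagents that add atoms: chloromethyl methyl ether, COCCl
Why: Williamson-type MOM protection alkylates the 4-OH and one ortho OH, while the second ortho OH, held in a hydrogen bond to the formyl group, stays free; no stereocentre is formed.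

**Step 2**
Reactants: 2 2-hydroxy-4,6-bis(methoxymethoxy)benzaldehyde
Product: 3 2-(benzyloxy)-4,6-bis(methoxymethoxy)benzaldehyde
Conditions: BnBr (1.2 equiv), K2CO3, DMF, 60 °C
Reagents that add atoms: benzyl bromide, BrCc1ccccc1
Why: Williamson ether synthesis under forcing conditions benzylates the remaining chelated phenol, so the later O5 carries benzyl and the later O1 and O7 carry acid-labile MOM groups.

**Step 3**
Reactants: 3 2-(benzyloxy)-4,6-bis(methoxymethoxy)benzaldehyde
Product: 5 2-[2-(benzyloxy)-4,6-bis(methoxymethoxy)phenyl]acetaldehyde, via aryl oxirane 4 (not isolated)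
Conditions: Me3S+ I− (1.3 equiv), KOtBu, DMSO–THF, 0 °C → rt; work-up; then InCl3 (5 mol%), THF, 0 °C → rt
Reagents that add atoms: trimethylsulfonium iodide, C[S+](C)C.[I-]
Why: Corey–Chaykovsky epoxidation of the non-enolisable aldehyde is followed by a Lewis-acid Meinwald rearrangement, in which the very electron-rich benzylic C–O bond of 4 ionises and a 1,2-hydride shift gives the arylacetaldehyde without touching the MOM or benzyl ethers.

**Step 4**
Reactants: 5 2-[2-(benzyloxy)-4,6-bis(methoxymethoxy)phenyl]acetaldehyde; 6 3,4-bis(benzyloxy)benzaldehyde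
Product: 7 (2S)-1-[3,4-bis(benzyloxy)phenyl]-3-[2-(benzyloxy)-4,6-bis(methoxymethoxy)phenyl]-2-hydroxypropan-1-one
Conditions: 6 (2 equiv), 5-[hydroxy(diphenyl)methyl]-2-(pentafluorophenyl)-6,7-dihydro-5H-pyrrolo[2,1-c][1,2,4]triazol-2-ium tetrafluoroborate (10 mol%, as the antipode that leads to the (S)-ketol), Rb2CO3 (10 mol%), 4 Å MS, THF, 0 °C; 5 added over 8 h
Reagents that add atoms: none
Why: Proposed new method: a chiral-triazolylidene cross-benzoin (acyl-anion umpolung through the Breslow intermediate) in which the electron-rich aldehyde 6, a poor acceptor held in excess, is the only acyl-anion donor and the more electrophilic aldehyde 5, kept at low concentration by slow addition and hydrogen-bonded to the catalyst carbinol, is the only acceptor, so that attack of the enaminol on one carbonyl face sets the (S) carbinol centre (the later C3) and gives the conjugated, thermodynamically preferred aryl ketol; the closest known reaction types are the triazolium-catalysed enantioselective benzoin condensation, the chemoselective NHC cross-benzoin of aryl aldehyde donors with N-protected α-amino aldehyde acceptors, and thiamine-dependent enzymatic carboligation of aryl aldehydes with aliphatic aldehydes.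

**Step 5**
Reactants: 7 (2S)-1-[3,4-bis(benzyloxy)phenyl]-3-[2-(benzyloxy)-4,6-bis(methoxymethoxy)phenyl]-2-hydroxypropan-1-one
Product: 10 (2R,3S)-5-(benzyloxy)-2-[3,4-bis(benzyloxy)phenyl]-3,4-dihydro-2H-chromene-3,7-diol, via bisphenol ketol 8 (not isolated), via cyclic methyl ketal 9 (not isolated)
Conditions: HCl (1.25 M in MeOH), CH2Cl2–MeOH, 0 °C → rt; evaporate; then Et3SiH (3 equiv), TFA (5 equiv), CH2Cl2, −40 → −10 °C; NaHCO3 quench
Reagents that add atoms: none
Why: Acetal cleavage followed by Kishi-type ionic hydrogenation: acidic methanol removes both MOM groups, the freed ortho phenol closes onto the aryl ketone as the six-membered ketal 9, and TFA ionises this to the 2-aryl oxocarbenium ion, which Et3SiH reduces by axial hydride delivery on the half-chair with the C3 hydroxyl pseudo-equatorial, giving the 2,3-trans (2R) flavan as in the reduction of aryl C-glycoside ketals while C3 is untouched.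

**Step 6**
Reactants: 10 (2R,3S)-5-(benzyloxy)-2-[3,4-bis(benzyloxy)phenyl]-3,4-dihydro-2H-chromene-3,7-diol; 11 3,4,5-tris(benzyloxy)benzoyl chloride
Product: 12 (2R,3S)-5-(benzyloxy)-2-[3,4-bis(benzyloxy)phenyl]-3-hydroxy-3,4-dihydro-2H-chromen-7-yl 3,4,5-tris(benzyloxy)benzoate
Conditions: 11 (1.05 equiv), K2CO3, acetone, 0 °C → rt
Reagents that add atoms: none
Why: Schotten–Baumann-type acylation is chemoselective because K2CO3 deprotonates only the single free phenol, and the phenoxide is acylated far faster than the neutral secondary 3-OH; no stereocentre is affected.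

**Step 7**
Reactants: 12 (2R,3S)-5-(benzyloxy)-2-[3,4-bis(benzyloxy)phenyl]-3-hydroxy-3,4-dihydro-2H-chromen-7-yl 3,4,5-tris(benzyloxy)benzoate
Product: 13 (2R,3S)-2-(3,4-dihydroxyphenyl)-3,5-dihydroxy-3,4-dihydro-2H-chromen-7-yl 3,4,5-trihydroxybenzoate
Conditions: H2 (1 atm), Pd(OH)2/C, THF–EtOAc, rt
Reagents that add atoms: none
Why: Heterogeneous hydrogenolysis over palladium in a neutral aprotic solvent removes all six benzyl ethers and leaves the aryl gallate ester, the ring C benzylic ether and both stereocentres intact, as in the last step of known catechin gallate syntheses.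

**Compound list**
1 | 2,4,6-trihydroxybenzaldehyde | O=Cc1c(O)cc(O)cc1O | starting material
2 | 2-hydroxy-4,6-bis(methoxymethoxy)benzaldehyde | O=Cc1c(O)cc(OCOC)cc1OCOC | intermediate
3 | 2-(benzyloxy)-4,6-bis(methoxymethoxy)benzaldehyde | O=Cc1c(OCc2ccccc2)cc(OCOC)cc1OCOC | intermediate
4 | 2-[2-(benzyloxy)-4,6-bis(methoxymethoxy)phenyl]oxirane (racemic, not isolated) | C1OC1c1c(OCc2ccccc2)cc(OCOC)cc1OCOC | intermediate
5 | 2-[2-(benzyloxy)-4,6-bis(methoxymethoxy)phenyl]acetaldehyde | O=CCc1c(OCc2ccccc2)cc(OCOC)cc1OCOC | intermediate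
6 | 3,4-bis(benzyloxy)benzaldehyde | O=Cc1ccc(OCc2ccccc2)c(OCc2ccccc2)c1 | starting material
7 | (2S)-1-[3,4-bis(benzyloxy)phenyl]-3-[2-(benzyloxy)-4,6-bis(methoxymethoxy)phenyl]-2-hydroxypropan-1-one | O=C(c1ccc(OCc2ccccc2)c(OCc2ccccc2)c1)[C@@H](O)Cc1c(OCc2ccccc2)cc(OCOC)cc1OCOC | intermediate
8 | (2S)-1-[3,4-bis(benzyloxy)phenyl]-3-[2-(benzyloxy)-4,6-dihydroxyphenyl]-2-hydroxypropan-1-one (not isolated) | O=C(c1ccc(OCc2ccccc2)c(OCc2ccccc2)c1)[C@@H](O)Cc1c(OCc2ccccc2)cc(O)cc1O | intermediate
9 | (3S)-5-(benzyloxy)-2-[3,4-bis(benzyloxy)phenyl]-2-methoxy-3,4-dihydro-2H-chromene-3,7-diol (both C2 epimers, not isolated) | COC1(c2ccc(OCc3ccccc3)c(OCc3ccccc3)c2)Oc2cc(O)cc(OCc3ccccc3)c2C[C@@H]1O | intermediate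
10 | (2R,3S)-5-(benzyloxy)-2-[3,4-bis(benzyloxy)phenyl]-3,4-dihydro-2H-chromene-3,7-diol (5,3',4'-tri-O-benzylcatechin) | Oc1cc(OCc2ccccc2)c2c(c1)O[C@H](c1ccc(OCc3ccccc3)c(OCc3ccccc3)c1)[C@@H](O)C2 | intermediate
11 | 3,4,5-tris(benzyloxy)benzoyl chloride (bought; also one operation from the commercial acid) | O=C(Cl)c1cc(OCc2ccccc2)c(OCc2ccccc2)c(OCc2ccccc2)c1 | starting material
12 | (2R,3S)-5-(benzyloxy)-2-[3,4-bis(benzyloxy)phenyl]-3-hydroxy-3,4-dihydro-2H-chromen-7-yl 3,4,5-tris(benzyloxy)benzoate | O=C(Oc1cc(OCc2ccccc2)c2c(c1)O[C@H](c1ccc(OCc3ccccc3)c(OCc3ccccc3)c1)[C@@H](O)C2)c1cc(OCc2ccccc2)c(OCc2ccccc2)c(OCc2ccccc2)c1 | intermediate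
13 | (2R,3S)-2-(3,4-dihydroxyphenyl)-3,5-dihydroxy-3,4-dihydro-2H-chromen-7-yl 3,4,5-trihydroxybenzoate | O=C(Oc1cc(O)c2c(c1)O[C@H](c1ccc(O)c(O)c1)[C@@H](O)C2)c1cc(O)c(O)c(O)c1 | target

**Total step count:** 7. **Longest linear sequence:** 7 steps (1 → 13); 6 and 11 are bought.

**Steps most likely to fail, with fallbacks**

Step 4 (cross versus homo coupling, regiochemistry and enantioselectivity of the cross-benzoin). The fallback sets out from 5 and 6 and comes back at 7. It keeps the acyl-anion coupling but moves the asymmetric induction to a later reduction. Aldehydes 5 and 6 (6 in excess) are coupled with the achiral salt 3-benzyl-5-(2-hydroxyethyl)-4-methylthiazolium chloride and Et3N in EtOH at 70 °C under thermodynamic control. This gives the racemic 2-hydroxy-1-one ketol F1, and any regioisomeric 1-hydroxy-2-one ketol F2 is carried along. Dess–Martin periodinane (CH2Cl2, NaHCO3) converts both ketols into the same 1,2-diketone F3. Transfer hydrogenation with RuCl(p-cymene)[(S,S)-N-tosyl-1,2-diphenylethylenediamide] in HCO2H–Et3N at 10 °C then reduces only the non-conjugated carbonyl next to the CH2 group, giving 7.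

Step 5 (over-reduction or ring-opening at the benzylic carbon, Friedel–Crafts side reactions of the free phloroglucinol ring, trans/cis ratio). The fallback sets out from 7 and comes back at 10. It closes ring C by SN2 etherification instead of oxocarbenium reduction. TBSOTf and 2,6-lutidine give the silyl ether F4. LiBH(s-Bu)3 in THF at −78 °C reduces the ketone under Felkin–Anh control to the syn (1S,2S) alcohol F5. HCl in MeOH removes both MOM groups and the silyl group to give the (1S,2S) diol bisphenol F6. Intramolecular Mitsunobu etherification (PPh3, DIAD, THF, 0 °C) of the ortho phenol onto the benzylic carbinol, with inversion, gives 10.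

Step 3 (lability of the electron-rich oxirane and arylacetaldehyde, MOM ethers under Lewis acid). The fallback sets out from 3 and comes back at 5. It replaces the epoxide rearrangement by a Wittig homologation. (Methoxymethyl)triphenylphosphonium chloride and KOtBu in THF at 0 °C give the E/Z methyl enol ether F7. Neutral hydrolysis with Hg(OAc)2 in THF–H2O, then KI, gives 5.

**Further compounds**
F1 | step 4 | racemic 1-[3,4-bis(benzyloxy)phenyl]-3-[2-(benzyloxy)-4,6-bis(methoxymethoxy)phenyl]-2-hydroxypropan-1-one | O=C(c1ccc(OCc2ccccc2)c(OCc2ccccc2)c1)C(O)Cc1c(OCc2ccccc2)cc(OCOC)cc1OCOC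
F2 | step 4 | racemic 1-[3,4-bis(benzyloxy)phenyl]-3-[2-(benzyloxy)-4,6-bis(methoxymethoxy)phenyl]-1-hydroxypropan-2-one | OC(c1ccc(OCc2ccccc2)c(OCc2ccccc2)c1)C(=O)Cc1c(OCc2ccccc2)cc(OCOC)cc1OCOC
F3 | step 4 | 1-[3,4-bis(benzyloxy)phenyl]-3-[2-(benzyloxy)-4,6-bis(methoxymethoxy)phenyl]propane-1,2-dione | O=C(c1ccc(OCc2ccccc2)c(OCc2ccccc2)c1)C(=O)Cc1c(OCc2ccccc2)cc(OCOC)cc1OCOC
F4 | step 5 | (2S)-1-[3,4-bis(benzyloxy)phenyl]-3-[2-(benzyloxy)-4,6-bis(methoxymethoxy)phenyl]-2-[(tert-butyldimethylsilyl)oxy]propan-1-one | O=C(c1ccc(OCc2ccccc2)c(OCc2ccccc2)c1)[C@@H](O[Si](C)(C)C(C)(C)C)Cc1c(OCc2ccccc2)cc(OCOC)cc1OCOC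
F5 | step 5 | (1S,2S)-1-[3,4-bis(benzyloxy)phenyl]-3-[2-(benzyloxy)-4,6-bis(methoxymethoxy)phenyl]-2-[(tert-butyldimethylsilyl)oxy]propan-1-ol | O[C@@H](c1ccc(OCc2ccccc2)c(OCc2ccccc2)c1)[C@@H](O[Si](C)(C)C(C)(C)C)Cc1c(OCc2ccccc2)cc(OCOC)cc1OCOC
F6 | step 5 | (1S,2S)-1-[3,4-bis(benzyloxy)phenyl]-3-[2-(benzyloxy)-4,6-dihydroxyphenyl]propane-1,2-diol | O[C@@H](c1ccc(OCc2ccccc2)c(OCc2ccccc2)c1)[C@@H](O)Cc1c(OCc2ccccc2)cc(O)cc1O
F7 | step 3 | 1-(benzyloxy)-2-(2-methoxyethenyl)-3,5-bis(methoxymethoxy)benzene (E/Z mixture) | COC=Cc1c(OCc2ccccc2)cc(OCOC)cc1OCOC
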